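**Retrosynthetic overview**
1. The ketone carbon joining C8 of the coumarin benzo ring (flanked by the C7 oxygen and the ring oxygen on C8a) to C1' of the cyclohexene ring carries only its oxygen, so it is supplied as carbon monoxide: 28 ⇒ 27 ⇒ 8-iodocoumarin 9 + CO 26 + cyclohexenylstannane 25, with both C–C bonds to the carbonyl made in one palladium-catalysed step.
2. Coumarin 9: the pyranone ring is closed first onto the purchased benzene ring (Pechmann). Iodine at C8 then blocks that position, so the Claisen rearrangement of the 7-O-(1,1-dimethylallyl) ether delivers the linear prenyl group to C6; the iodine later serves as the coupling handle.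
3. Stannane 25: the carbocycle is bought as cyclohexenone. C5' comes from a catalytic asymmetric methyl addition; C6' and C1'' are set together by hydroboration of an (E)-ethylidene group anti to that methyl (cis ring pattern); ketone → enol triflate → stannane fixes the alkene position.
4. Ring order: pyranone ring (step 1) only; no ring is formed in the coupling; one acid treatment removes the MOM and silyl groups.

Key step: step 15

Remark on the chemistry: the target is read as 5'R,6'R,1''S with the C5' methyl and the C6' hydroxyethyl group cis on the ring, and the Pechmann closure on 1 is assumed to occur para to the free hydroxyl, giving the 7-hydroxy-5-methoxy isomer.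

**Coumarin fragment**

Step 1
Reactants: 1 5-methoxyresorcinol; 2 ethyl 2-methylacetoacetate
Product: 3 7-hydroxy-5-methoxy-3,4-dimethyl-2H-chromen-2-one
Conditions: conc. H2SO4, 0 °C → rt
Reagents that add atoms: none
Why: Pechmann condensation, in which acid-mediated transesterification, ring closure ortho to the ester oxygen and para to the free hydroxyl of the doubly activated arene, and dehydration should give the 3,4-dimethylcoumarin with the hydroxyl at C7 and the methoxy at C5.

Step 2
Reactants: 3 7-hydroxy-5-methoxy-3,4-dimethyl-2H-chromen-2-one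
Product: 4 7-hydroxy-8-iodo-5-methoxy-3,4-dimethyl-2H-chromen-2-one
Conditions: N-iodosuccinimide (1.0 equiv), MeCN, 0 °C
Reagents that add atoms: N-iodosuccinimide O=C1CCC(=O)N1I
Why: Electrophilic aromatic iodination of a 7-hydroxycoumarin should go to C8, between the hydroxyl and the ring oxygen, because C6 is screened by the 5-methoxy group that the peri C4 methyl forces to point toward C6.

Step 3
Reactants: 4 7-hydroxy-8-iodo-5-methoxy-3,4-dimethyl-2H-chromen-2-one; 5 3-chloro-3-methylbut-1-yne
Product: 6 8-iodo-5-methoxy-3,4-dimethyl-7-[(2-methylbut-3-yn-2-yl)oxy]-2H-chromen-2-one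
Conditions: CuCl2 (cat.), DBU, MeCN, 0 °C → rt
Reagents that add atoms: none
Why: Copper-catalysed propargylic O-alkylation is the usual way to place a tertiary propargyl group on a hindered, acidic phenol, and at this temperature the aryl iodide should not react.

Step 4
Reactants: 6 8-iodo-5-methoxy-3,4-dimethyl-7-[(2-methylbut-3-yn-2-yl)oxy]-2H-chromen-2-one
Product: 7 8-iodo-5-methoxy-3,4-dimethyl-7-[(2-methylbut-3-en-2-yl)oxy]-2H-chromen-2-one
Conditions: H2 (1 atm), Pd/CaCO3 poisoned with Pb(OAc)2, quinoline, EtOAc, rt
Reagents that add atoms: none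
Why: Semihydrogenation of a terminal alkyne over poisoned palladium stops at the alkene, and the poisoned catalyst at room temperature is expected to leave the aryl C–I bond and the tetrasubstituted coumarin alkene alone.

Step 5
Reactants: 7 8-iodo-5-methoxy-3,4-dimethyl-7-[(2-methylbut-3-en-2-yl)oxy]-2H-chromen-2-one
Product: 8 7-hydroxy-8-iodo-5-methoxy-3,4-dimethyl-6-(3-methylbut-2-en-1-yl)-2H-chromen-2-one
Conditions: PhNEt2, 130 °C
Reagents that add atoms: none
Why: Aromatic Claisen rearrangement, in which the allyl unit must migrate to C6 because C8 is occupied by iodine, the allylic inversion turning the tertiary ether into the linear 3-methylbut-2-enyl group before tautomerisation restores the phenol.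

Step 6
Reactants: 8 7-hydroxy-8-iodo-5-methoxy-3,4-dimethyl-6-(3-methylbut-2-en-1-yl)-2H-chromen-2-one
Product: 9 8-iodo-5-methoxy-7-(methoxymethoxy)-3,4-dimethyl-6-(3-methylbut-2-en-1-yl)-2H-chromen-2-one
Conditions: MOMCl, i-Pr2NEt, CH2Cl2, 0 °C → rt
Reagents that add atoms: chloromethyl methyl ether COCCl
Why: Williamson-type O-alkylation of the acidic phenol caps the C7 hydroxyl so that it cannot intercept the acylpalladium species in step 15.

**Stannane fragment**

Step 7
Reactants: 10 cyclohex-2-en-1-one; 11 dimethylzinc; 12 acetaldehyde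
Product: 14 (2R,3R)-2-(1-hydroxyethyl)-3-methylcyclohexan-1-one (both carbinol epimers), via methylzinc enolate 13 (not isolated)
Conditions: Cu(OTf)2 (2 mol %), (R,S,S)-phosphoramidite of 1,1'-bi-2-naphthol and bis(1-phenylethyl)amine (4 mol %), toluene, −30 °C; then 12, −30 → 0 °C; aq. NH4Cl
Reagents that add atoms: none
Why: Copper/phosphoramidite-catalysed asymmetric conjugate addition sets C3 (the future C5') as R by ligand control (the antipode of the ligand that gives (S)-3-alkylcyclohexanones is chosen), and the zinc enolate formed regiospecifically at C2 undergoes aldol addition to acetaldehyde anti to the new methyl, the carbinol configuration being irrelevant because it is erased in step 8.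

Step 8
Reactants: 14 (2R,3R)-2-(1-hydroxyethyl)-3-methylcyclohexan-1-one
Product: 16 (2E,3R)-2-ethylidene-3-methylcyclohexan-1-one, via mesylate 15 (not isolated)
Conditions: MsCl, Et3N, CH2Cl2, 0 °C; then DBU, 0 °C → rt
Reagents that add atoms: methanesulfonyl chloride CS(=O)(=O)Cl (its atoms remain only in 15)
Why: Mesylation followed by E1cB elimination through the ketone enolate should give the conjugated exocyclic enone as the E isomer from both carbinol epimers, and C3 should keep its configuration because allylic 1,3-strain holds its methyl axial and its C–H bond in the enone plane, where it is not acidified.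

Step 9
Reactants: 16 (2E,3R)-2-ethylidene-3-methylcyclohexan-1-one
Product: 17 (6E,7R)-6-ethylidene-7-methyl-1,4-dioxaspiro[4.5]decane
Conditions: (TMSOCH2)2, TMSOTf (5 mol %), CH2Cl2, −78 → −40 °C; pyridine quench
Reagents that add atoms: 1,2-bis(trimethylsilyloxy)ethane C[Si](C)(C)OCCO[Si](C)(C)C
Why: Aprotic ketalisation with the bis-silyl glycol ether and catalytic silyl triflate at low temperature protects enones without moving the double bond, which here would destroy both the C7 stereocentre and the E geometry.

Step 10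
Reactants: 17 (6E,7R)-6-ethylidene-7-methyl-1,4-dioxaspiro[4.5]decane
Product: 19 (1S)-1-[(6S,7R)-7-methyl-1,4-dioxaspiro[4.5]decan-6-yl]ethan-1-ol, via alkylborane 18 (not isolated)
Conditions: BH3·THF, THF, 0 °C → rt; then aq. NaOH, H2O2, 0 °C → rt
Reagents that add atoms: borane–tetrahydrofuran [BH3-][O+]1CCCC1 (boron remains only in 18); hydrogen peroxide OO
Why: Hydroboration–oxidation, in which syn addition of H–B from the alkene face opposite the axial C7 methyl, with boron on the less substituted ethylidene carbon remote from the acetal oxygens, places the ring hydrogen trans to the methyl (side chain cis, 6S) and, because the alkene is E, makes the carbinol carbon S in the same event, the C–B oxidation proceeding with retention.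

Step 11
Reactants: 19 (1S)-1-[(6S,7R)-7-methyl-1,4-dioxaspiro[4.5]decan-6-yl]ethan-1-ol
Product: 20 tert-butyl(dimethyl){(1S)-1-[(6S,7R)-7-methyl-1,4-dioxaspiro[4.5]decan-6-yl]ethoxy}silane
Conditions: TBSOTf, 2,6-lutidine, CH2Cl2, −78 → 0 °C
Reagents that add atoms: tert-butyldimethylsilyl trifluoromethanesulfonate CC(C)(C)[Si](C)(C)OS(=O)(=O)C(F)(F)F
Why: O-Silylation with the silyl triflate and a hindered base is the reliable choice for a crowded secondary alcohol, and the buffered low-temperature medium leaves the dioxolane intact.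

Step 12
Reactants: 20 tert-butyl(dimethyl){(1S)-1-[(6S,7R)-7-methyl-1,4-dioxaspiro[4.5]decan-6-yl]ethoxy}silane
Product: 21 (2S,3R)-2-[(1S)-1-{[tert-butyl(dimethyl)silyl]oxy}ethyl]-3-methylcyclohexan-1-one
Conditions: PPTS, acetone/H2O (10:1), 40 °C
Reagents that add atoms: water O
Why: Mild acid-catalysed acetal hydrolysis with a pyridinium salt spares the secondary silyl ether and should be too weak to enolise the ketone toward the hindered C2, so the cis arrangement is kept.

Step 13
Reactants: 21 (2S,3R)-2-[(1S)-1-{[tert-butyl(dimethyl)silyl]oxy}ethyl]-3-methylcyclohexan-1-one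
Product: 23 (5R,6S)-6-[(1S)-1-{[tert-butyl(dimethyl)silyl]oxy}ethyl]-5-methylcyclohex-1-en-1-yl trifluoromethanesulfonate, via potassium enolate 22 (not isolated)
Conditions: KN(SiMe3)2, THF, −78 °C; then PhNTf2, −78 → 0 °C
Reagents that add atoms: potassium bis(trimethylsilyl)amide C[Si](C)(C)[N-][Si](C)(C)C.[K+] (potassium remains only in 22); N-phenylbis(trifluoromethanesulfonimide) O=S(=O)(N(c1ccccc1)S(=O)(=O)C(F)(F)F)C(F)(F)F
Why: Kinetic deprotonation by the bulky amide occurs at the unhindered C6 methylene rather than the tertiary C2, and O-triflation of the enolate gives the enol triflate with its double bond away from the stereocentres.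

Step 14
Reactants: 23 (5R,6S)-6-[(1S)-1-{[tert-butyl(dimethyl)silyl]oxy}ethyl]-5-methylcyclohex-1-en-1-yl trifluoromethanesulfonate; 24 hexamethylditin
Product: 25 tert-butyl(dimethyl){(1S)-1-[(1S,6R)-6-methyl-2-(trimethylstannyl)cyclohex-2-en-1-yl]ethoxy}silane
Conditions: Me3SnSnMe3, Pd(PPh3)4 (5 mol %), LiCl, THF, 65 °C
Reagents that add atoms: none
Why: Palladium-catalysed stannylation of an enol triflate with a distannane (oxidative addition, tin-to-palladium transmetalation, reductive elimination, with LiCl stabilising the alkenylpalladium species) replaces the triflate by tin without touching the alkene position or the stereocentres.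

**Coupling and deprotection**

Step 15
Reactants: 9 8-iodo-5-methoxy-7-(methoxymethoxy)-3,4-dimethyl-6-(3-methylbut-2-en-1-yl)-2H-chromen-2-one; 25 tert-butyl(dimethyl){(1S)-1-[(1S,6R)-6-methyl-2-(trimethylstannyl)cyclohex-2-en-1-yl]ethoxy}silane; 26 carbon monoxide
Product: 27 8-{[(5R,6R)-6-[(1S)-1-{[tert-butyl(dimethyl)silyl]oxy}ethyl]-5-methylcyclohex-1-en-1-yl]carbonyl}-5-methoxy-7-(methoxymethoxy)-3,4-dimethyl-6-(3-methylbut-2-en-1-yl)-2H-chromen-2-one
Conditions: Pd(PPh3)4 (10 mol %), CuI (20 mol %), CO (4 bar), DMF, 80 °C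
Reagents that add atoms: none
Why: Zerovalent palladium inserts into the C8–I bond of 9, CO inserts into the crowded aryl–palladium bond to give the aroylpalladium iodide, the cyclohexenyl group passes from tin (through the alkenylcopper formed with CuI) to palladium, and reductive elimination forms the ketone, so the C8–C(=O) and C(=O)–C1' bonds arise in one catalytic cycle. The closest known reaction type is the carbonylative Stille coupling of aryl iodides with alkenylstannanes to aryl alkenyl ketones. No ring is closed and no stereocentre is created; C5', C6' and C1'' come unchanged from 25 and the alkenyl group is transferred with its double bond in place. The step needs carbonylative rather than direct coupling, which the two ortho oxygen substituents (on C7 and C8a) secure by retarding transmetalation at the arylpalladium stage and making CO insertion, which relieves the crowding, the faster path, with CO pressure reinforcing this. It also needs transfer of the sp2 group rather than a methyl group from tin, which the normal transfer order of stannanes and the copper co-catalyst should secure; trimethyl- rather than tributylstannane is used because the tin-bearing carbon is flanked by the branched C6' substituent.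

Step 16
Reactants: 27 8-{[(5R,6R)-6-[(1S)-1-{[tert-butyl(dimethyl)silyl]oxy}ethyl]-5-methylcyclohex-1-en-1-yl]carbonyl}-5-methoxy-7-(methoxymethoxy)-3,4-dimethyl-6-(3-methylbut-2-en-1-yl)-2H-chromen-2-one
Product: 28 7-hydroxy-8-{[(5R,6R)-6-[(1S)-1-hydroxyethyl]-5-methylcyclohex-1-en-1-yl]carbonyl}-5-methoxy-3,4-dimethyl-6-(3-methylbut-2-en-1-yl)-2H-chromen-2-one
Conditions: HCl (1 M) in MeOH, 0 °C → rt
Reagents that add atoms: none
Why: Acid-catalysed acetal exchange cleaves the aryl MOM ether (helped by the neighbouring ketone) and methanolysis removes the secondary silyl ether in the same flask, the dilute acid at or below room temperature being chosen so that the freed phenol does not add to the prenyl alkene or the enone.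

**Compound list**
1 | 5-methoxyresorcinol | COc1cc(O)cc(O)c1 | starting material
2 | ethyl 2-methylacetoacetate | CCOC(=O)C(C)C(C)=O | starting material
3 | 7-hydroxy-5-methoxy-3,4-dimethyl-2H-chromen-2-one | COc1cc(O)cc2oc(=O)c(C)c(C)c12 | intermediate
4 | 7-hydroxy-8-iodo-5-methoxy-3,4-dimethyl-2H-chromen-2-one | COc1cc(O)c(I)c2oc(=O)c(C)c(C)c12 | intermediate
5 | 3-chloro-3-methylbut-1-yne | CC(C)(Cl)C#C | starting material
6 | 8-iodo-5-methoxy-3,4-dimethyl-7-[(2-methylbut-3-yn-2-yl)oxy]-2H-chromen-2-one | COc1cc(OC(C)(C)C#C)c(I)c2oc(=O)c(C)c(C)c12 | intermediate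
7 | 8-iodo-5-methoxy-3,4-dimethyl-7-[(2-methylbut-3-en-2-yl)oxy]-2H-chromen-2-one | COc1cc(OC(C)(C)C=C)c(I)c2oc(=O)c(C)c(C)c12 | intermediate
8 | 7-hydroxy-8-iodo-5-methoxy-3,4-dimethyl-6-(3-methylbut-2-en-1-yl)-2H-chromen-2-one | COc1c(CC=C(C)C)c(O)c(I)c2oc(=O)c(C)c(C)c12 | intermediate
9 | 8-iodo-5-methoxy-7-(methoxymethoxy)-3,4-dimethyl-6-(3-methylbut-2-en-1-yl)-2H-chromen-2-one | COCOc1c(CC=C(C)C)c(OC)c2c(C)c(C)c(=O)oc2c1I | intermediate
10 | cyclohex-2-en-1-one | O=C1C=CCCC1 | starting material
11 | dimethylzinc | C[Zn]C | starting material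
12 | acetaldehyde | CC=O | starting material
13 | methylzinc (3R)-3-methylcyclohex-1-en-1-olate | C[C@@H]1CCCC(O[Zn]C)=C1 | intermediate
14 | (2R,3R)-2-(1-hydroxyethyl)-3-methylcyclohexan-1-one, both carbinol epimers | O=C1CCC[C@@H](C)[C@@H]1C(C)O | intermediate
15 | 1-[(1R,2R)-2-methyl-6-oxocyclohexyl]ethyl methanesulfonate, both epimers at the sulfonate-bearing carbon | O=C1CCC[C@@H](C)[C@@H]1C(C)OS(C)(=O)=O | intermediate
16 | (2E,3R)-2-ethylidene-3-methylcyclohexan-1-one | C[C@@H]1CCCC(=O)/C1=C/C | intermediate
17 | (6E,7R)-6-ethylidene-7-methyl-1,4-dioxaspiro[4.5]decane | C[C@@H]1CCCC2(OCCO2)/C1=C/C | intermediate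
18 | [(1S)-1-[(6R,7R)-7-methyl-1,4-dioxaspiro[4.5]decan-6-yl]ethyl]borane (written as the monoalkylborane) | O1CCOC12CCC[C@@H](C)[C@H]2[C@H](C)B | intermediate
19 | (1S)-1-[(6S,7R)-7-methyl-1,4-dioxaspiro[4.5]decan-6-yl]ethan-1-ol | O1CCOC12CCC[C@@H](C)[C@H]2[C@H](C)O | intermediate
20 | tert-butyl(dimethyl){(1S)-1-[(6S,7R)-7-methyl-1,4-dioxaspiro[4.5]decan-6-yl]ethoxy}silane | O1CCOC12CCC[C@@H](C)[C@H]2[C@H](C)O[Si](C)(C)C(C)(C)C | intermediate
21 | (2S,3R)-2-[(1S)-1-{[tert-butyl(dimethyl)silyl]oxy}ethyl]-3-methylcyclohexan-1-one | O=C1CCC[C@@H](C)[C@H]1[C@H](C)O[Si](C)(C)C(C)(C)C | intermediate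
22 | potassium (5R,6S)-6-[(1S)-1-{[tert-butyl(dimethyl)silyl]oxy}ethyl]-5-methylcyclohex-1-en-1-olate | [K+].[O-]C1=CCC[C@@H](C)[C@H]1[C@H](C)O[Si](C)(C)C(C)(C)C | intermediate
23 | (5R,6S)-6-[(1S)-1-{[tert-butyl(dimethyl)silyl]oxy}ethyl]-5-methylcyclohex-1-en-1-yl trifluoromethanesulfonate | O=S(=O)(OC1=CCC[C@@H](C)[C@H]1[C@H](C)O[Si](C)(C)C(C)(C)C)C(F)(F)F | intermediate
24 | hexamethylditin | C[Sn](C)(C)[Sn](C)(C)C | starting material
25 | tert-butyl(dimethyl){(1S)-1-[(1S,6R)-6-methyl-2-(trimethylstannyl)cyclohex-2-en-1-yl]ethoxy}silane | C[Sn](C)(C)C1=CCC[C@@H](C)[C@H]1[C@H](C)O[Si](C)(C)C(C)(C)C | intermediate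
26 | carbon monoxide | [C-]#[O+] | starting material
27 | 8-{[(5R,6R)-6-[(1S)-1-{[tert-butyl(dimethyl)silyl]oxy}ethyl]-5-methylcyclohex-1-en-1-yl]carbonyl}-5-methoxy-7-(methoxymethoxy)-3,4-dimethyl-6-(3-methylbut-2-en-1-yl)-2H-chromen-2-one | COCOc1c(CC=C(C)C)c(OC)c2c(C)c(C)c(=O)oc2c1C(=O)C1=CCC[C@@H](C)[C@H]1[C@H](C)O[Si](C)(C)C(C)(C)C | intermediate
28 | 7-hydroxy-8-{[(5R,6R)-6-[(1S)-1-hydroxyethyl]-5-methylcyclohex-1-en-1-yl]carbonyl}-5-methoxy-3,4-dimethyl-6-(3-methylbut-2-en-1-yl)-2H-chromen-2-one | COc1c(CC=C(C)C)c(O)c(C(=O)C2=CCC[C@@H](C)[C@H]2[C@H](C)O)c2oc(=O)c(C)c(C)c12 | target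

**Step count**
Total: 16 steps. Longest linear sequence: 10 steps (steps 7 to 16, from cyclohex-2-en-1-one); the coumarin branch (steps 1 to 6) joins at step 15.

**Steps most likely to fail**

Step 15. Transfer of the hindered cyclohexenyl group from tin may be too slow, so that direct coupling without CO, methyl transfer from tin or protodestannylation takes over. The fallback builds the ketone by addition and oxidation; it sets out from 9 and 25 and returns at 27. Reductive carbonylation of 9 (Pd(OAc)2, 1,3-bis(diphenylphosphino)propane, CO, Et3SiH, Na2CO3, DMF, 80 °C) should give 5-methoxy-7-(methoxymethoxy)-3,4-dimethyl-6-(3-methylbut-2-en-1-yl)-2-oxo-2H-chromene-8-carbaldehyde F1. Tin–lithium exchange on 25 (MeLi, THF, −78 °C) should give the cyclohexenyllithium F2. Addition of F2 to F1 at −78 °C, where the aldehyde reacts far faster than the lactone, should give the secondary alcohol F3 as a mixture of carbinol epimers, and oxidation with Dess–Martin periodinane should give 27.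

Step 10. Facial selectivity of borane delivery may be poor, or some boron may add at the ring carbon, eroding the cis pattern and the carbinol configuration. The fallback sets out from enone 16 and returns at ketone 21, bypassing steps 9 to 12. Copper-catalysed conjugate borylation (CuCl, NaOt-Bu, a chiral Josiphos-type bisphosphine, bis(pinacolato)diboron, MeOH, THF) places boron on the ethylidene carbon under ligand control, and the enolate is protonated kinetically anti to the axial methyl to give the β-boryl ketone F4. Oxidation with NaBO3 should give (2S,3R)-2-[(1S)-1-hydroxyethyl]-3-methylcyclohexan-1-one F5, and silylation (TBSOTf, 2,6-lutidine) gives 21.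

Step 16. The freed phenol may add under acid to the prenyl alkene (chroman formation) or to the enone, or the crowded silyl ether may be removed incompletely. The fallback is a two-stage deprotection that avoids protic acid; it sets out from 27 and returns at 28. HF·pyridine in THF/pyridine should remove only the silyl group, giving the MOM-protected alcohol F6. MgBr2·OEt2 in Et2O/CH2Cl2 should then cleave the aryl MOM ether by chelation between the C7 oxygen and the ketone, giving 28.

**Further compounds**
F1 | step 15 | 5-methoxy-7-(methoxymethoxy)-3,4-dimethyl-6-(3-methylbut-2-en-1-yl)-2-oxo-2H-chromene-8-carbaldehyde | COCOc1c(CC=C(C)C)c(OC)c2c(C)c(C)c(=O)oc2c1C=O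
F2 | step 15 | {(5R,6R)-6-[(1S)-1-{[tert-butyl(dimethyl)silyl]oxy}ethyl]-5-methylcyclohex-1-en-1-yl}lithium | [Li]C1=CCC[C@@H](C)[C@H]1[C@H](C)O[Si](C)(C)C(C)(C)C
F3 | step 15 | 8-{[(5R,6R)-6-[(1S)-1-{[tert-butyl(dimethyl)silyl]oxy}ethyl]-5-methylcyclohex-1-en-1-yl](hydroxy)methyl}-5-methoxy-7-(methoxymethoxy)-3,4-dimethyl-6-(3-methylbut-2-en-1-yl)-2H-chromen-2-one, both carbinol epimers | COCOc1c(CC=C(C)C)c(OC)c2c(C)c(C)c(=O)oc2c1C(O)C1=CCC[C@@H](C)[C@H]1[C@H](C)O[Si](C)(C)C(C)(C)C
F4 | step 10 | (2R,3R)-3-methyl-2-[(1S)-1-(4,4,5,5-tetramethyl-1,3,2-dioxaborolan-2-yl)ethyl]cyclohexan-1-one | O=C1CCC[C@@H](C)[C@H]1[C@H](C)B1OC(C)(C)C(C)(C)O1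
F5 | step 10 | (2S,3R)-2-[(1S)-1-hydroxyethyl]-3-methylcyclohexan-1-one | O=C1CCC[C@@H](C)[C@H]1[C@H](C)O
F6 | step 16 | 8-{[(5R,6R)-6-[(1S)-1-hydroxyethyl]-5-methylcyclohex-1-en-1-yl]carbonyl}-5-methoxy-7-(methoxymethoxy)-3,4-dimethyl-6-(3-methylbut-2-en-1-yl)-2H-chromen-2-one | COCOc1c(CC=C(C)C)c(OC)c2c(C)c(C)c(=O)oc2c1C(=O)C1=CCC[C@@H](C)[C@H]1[C@H](C)O
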